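**Remark on the chemistry (assumption):** 5-chlororesorcinol, 4-bromoresorcinol, 3,5-dihydroxybenzaldehyde, 4-acetoxy-3-methoxystyrene and the D-fructose-derived Shi ketone are taken as commercial. Dihydrobenzofuran numbering (O1, C2, C3, C3a, C4–C7, C7a) is used throughout; the target is the trans-(2S,3S) isomer.

## Retrosynthetic overview

1. The (E)-guaiacylvinyl arm on C6 is cut back to a C6–Cl bond (Heck), and all phenols to protected forms (MOM ethers, tosylates, one acetate).
2. Key disconnection: O1–C7a and C3–C3a together. A 5-chloro-3-(methoxymethoxy)benzyne is inserted into the C3–O bond of an enantiopure trans-2,3-diaryloxirane (formal [3+2]). This closes the only ring made in the route, the dihydrofuran, and fixes both stereocentres.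
3. Enabling feature: the oxygen on C4 lies ortho to ring-fusion carbon C3a and meta to C7a, so the benzo ring is a 3-oxyaryne in disguise (oxygen adds to the distal carbon C7a, the carbanion forms at C3a). O1–C2–C3 is the O–C–C unit of a stilbene oxide; the 2,4-dioxygenated C2 aryl is carried as its bis-tosylate so that only the C3–O bond ionises.
4. Epoxide: Heck coupling to the (E)-stilbene, then Shi epoxidation. Aryne precursor: carbamate-directed ortho-silylation of mono-MOM 5-chlororesorcinol, then triflation.
5. End game: Heck with 4-acetoxy-3-methoxystyrene, MOM removal, basic cleavage of the sulfonates and the acetate.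

Key step: step 10

## Route

Step 1
Reactants: 1 5-chlororesorcinol
Product: 2 3-chloro-5-(methoxymethoxy)phenol
Conditions: MOMCl (1.0 equiv), i-Pr2NEt (1.1 equiv), CH2Cl2, 0 °C to rt; diol and bis-ether recycled
Reagents that add atoms: chloromethyl methyl ether (MOMCl), COCCl
Why: O-alkylation of a symmetrical resorcinol in which both hydroxyls are equivalent, so only the degree of alkylation has to be controlled by stoichiometry (statistical mono-protection).

Step 2
Reactants: 2 3-chloro-5-(methoxymethoxy)phenol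
Product: 3 3-chloro-5-(methoxymethoxy)phenyl N-isopropylcarbamate
Conditions: i-PrNCO (1.3 equiv), Et3N (0.2 equiv), CH2Cl2, rt
Reagents that add atoms: isopropyl isocyanate, CC(C)N=C=O
Why: Base-catalysed addition of the phenol to the isocyanate gives the O-aryl carbamate, a directing group for ortho-metalation that can later be removed under mild conditions.

Step 3
Reactants: 3 3-chloro-5-(methoxymethoxy)phenyl N-isopropylcarbamate
Product: 7 5-chloro-3-(methoxymethoxy)-2-(trimethylsilyl)phenyl N-isopropylcarbamate, via N-TBS carbamate 4 (not isolated), via aryllithium 5 (not isolated), via N-TBS C-TMS carbamate 6 (not isolated)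
Conditions: TBSOTf (1.1 equiv), TMEDA (1.1 equiv), Et2O, 0 °C to rt; then n-BuLi (2.2 equiv), TMEDA (2 equiv), −78 °C; then TMSCl (3 equiv), −78 °C to rt; aq NaHSO4
Reagents that add atoms: chlorotrimethylsilane, C[Si](C)(C)Cl; tert-butyldimethylsilyl triflate, CC(C)(C)[Si](C)(C)OS(=O)(=O)C(F)(F)F (its silyl group stands only in 4, 5 and 6); n-butyllithium, [Li]CCCC (its lithium stands only in 5)
Why: Directed ortho-metalation: the N-silylated carbamate and the MOM ether flank C2 and together direct lithiation there (the C–Cl bond is inert to n-BuLi at −78 °C and TBSOTf is consumed by N-silylation before it can attack the MOM ether), the aryllithium is C-silylated and the N–Si bond is hydrolysed on work-up.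

Step 4
Reactants: 7 5-chloro-3-(methoxymethoxy)-2-(trimethylsilyl)phenyl N-isopropylcarbamate
Product: 9 5-chloro-3-(methoxymethoxy)-2-(trimethylsilyl)phenyl trifluoromethanesulfonate, via silylphenol 8 (not isolated)
Conditions: DBU (1.5 equiv), Et2NH (1.2 equiv), MeCN, 40 °C; then PhNTf2 (1.5 equiv), rt
Reagents that add atoms: N-phenylbis(trifluoromethanesulfonimide), O=S(=O)(N(c1ccccc1)S(=O)(=O)C(F)(F)F)C(F)(F)F
Why: E1cB cleavage of the N–H carbamate (the isocyanate is scavenged by Et2NH) frees the phenoxide, which is triflated in the same flask to give the 2-(trimethylsilyl)aryl triflate aryne precursor.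

Step 5
Reactants: 10 4-bromoresorcinol
Product: 11 4-bromo-1,3-phenylene bis(4-methylbenzenesulfonate)
Conditions: TsCl (2.3 equiv), Et3N (3 equiv), DMAP (5 mol%), CH2Cl2, 0 °C to rt
Reagents that add atoms: 4-toluenesulfonyl chloride, Cc1ccc(cc1)S(Cl)(=O)=O
Why: O-Sulfonylation of both phenols; tosylates are chosen because they turn the donor ring into an acceptor ring for the key step and are inert to the palladium catalysts used later.

Step 6
Reactants: 12 3,5-dihydroxybenzaldehyde
Product: 13 3,5-bis(methoxymethoxy)benzaldehyde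
Conditions: MOMCl (2.5 equiv), i-Pr2NEt (3 equiv), CH2Cl2, 0 °C to rt
Reagents that add atoms: chloromethyl methyl ether (MOMCl), COCCl
Why: Exhaustive O-alkylation of the two phenols as MOM ethers, which are stable to base, fluoride and palladium and only weakly electron-withdrawing from the meta positions.

Step 7
Reactants: 13 3,5-bis(methoxymethoxy)benzaldehyde
Product: 14 1,3-bis(methoxymethoxy)-5-vinylbenzene
Conditions: Ph3PCH3Br (1.3 equiv), KOt-Bu (1.25 equiv), THF, 0 °C to rt
Reagents that add atoms: methyltriphenylphosphonium bromide, C[P+](c1ccccc1)(c1ccccc1)c1ccccc1.[Br-]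
Why: Wittig methylenation of an aromatic aldehyde with the non-stabilised ylide gives the styrene.

Step 8
Reactants: 11 4-bromo-1,3-phenylene bis(4-methylbenzenesulfonate); 14 1,3-bis(methoxymethoxy)-5-vinylbenzene
Product: 15 4-[(E)-2-[3,5-bis(methoxymethoxy)phenyl]ethenyl]-1,3-phenylene bis(4-methylbenzenesulfonate)
Conditions: Pd(OAc)2 (3 mol%), P(o-tol)3 (9 mol%), Et3N (2 equiv), DMF, 100 °C
Reagents that add atoms: none
Why: Mizoroki–Heck reaction: oxidative addition into the C–Br bond (aryl tosylates are inert to this catalyst), syn-carbopalladation at the terminal alkene carbon and syn-β-hydride elimination should give the (E)-stilbene.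

Step 9
Reactants: 15 4-[(E)-2-[3,5-bis(methoxymethoxy)phenyl]ethenyl]-1,3-phenylene bis(4-methylbenzenesulfonate)
Product: 16 4-[(2R,3R)-3-[3,5-bis(methoxymethoxy)phenyl]oxiran-2-yl]-1,3-phenylene bis(4-methylbenzenesulfonate)
Conditions: D-fructose-derived Shi ketone (30 mol%), Oxone (1.6 equiv), K2CO3 (6 equiv), Bu4NHSO4 (5 mol%), MeCN–DMM/aq borate–EDTA buffer (pH 10.5), 0 °C
Reagents that add atoms: potassium peroxymonosulfate (active component of Oxone), [K+].[O-]S(=O)(=O)OO
Why: Shi asymmetric epoxidation: the chiral dioxirane formed in situ transfers oxygen through a spiro transition state to the face of the (E)-alkene that gives the (R,R)-trans-epoxide, the alkene geometry being conserved and the buffered medium sparing tosylates and MOM ethers.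

Step 10
Reactants: 16 4-[(2R,3R)-3-[3,5-bis(methoxymethoxy)phenyl]oxiran-2-yl]-1,3-phenylene bis(4-methylbenzenesulfonate); 9 5-chloro-3-(methoxymethoxy)-2-(trimethylsilyl)phenyl trifluoromethanesulfonate
Product: 19 4-[(2S,3S)-3-[3,5-bis(methoxymethoxy)phenyl]-6-chloro-4-(methoxymethoxy)-2,3-dihydro-1-benzofuran-2-yl]-1,3-phenylene bis(4-methylbenzenesulfonate), via aryne 17 (not isolated), via aryloxonium betaine 18 (not isolated)
Conditions: CsF (4 equiv), 4 Å MS, MeCN–toluene (1:1), 40 °C; 9 (1.8 equiv) added over 6 h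
Reagents that add atoms: none
Why: Proposed new method: fluoride removes the TMS group of 9 and triflate leaves to give aryne 17, whose distal carbon (the future C7a) is attacked by the epoxide oxygen of 16 because the MOM-oxygen next to the other aryne carbon distorts the triple bond and stabilises the carbanion forming beside it (the remote chlorine is a minor perturbation), giving aryloxonium betaine 18. The strained oxonium then ionises at the benzylic C–O bond on the 3,5-bis(methoxymethoxy)phenyl side, since the other benzylic carbon bears the inductively deactivated 2,4-bis(tosyloxy)phenyl ring, and the ortho aryl carbanion collapses on this cation to form C3–C3a, so that overall the aryne is inserted into one C–O σ bond of the oxirane (formal [3+2], ring expansion from three to five members). The closest known reaction type is the fluoride-induced insertion of arynes into the benzylic C–O bond of styrene oxide to give 3-aryl-2,3-dihydrobenzofurans, together with the zwitterion chemistry of arynes with cyclic ethers; an internal diaryl epoxide with stereochemical read-out goes beyond that. The only ring closed is the dihydrofuran, by intramolecular carbanion–carbocation recombination to a five-membered ring (the electrophilic carbon is a free benzylic cation, so no Baldwin constraint applies). C2 keeps the configuration of the epoxide carbon because its C–O bond is never broken, and C3 is set by front-side (SNi-like) collapse on the face the oxygen left, which for the trans-epoxide is also the thermodynamically preferred trans arrangement of the two aryl groups. The step needs aryne regioselectivity (secured by the OMOM group), cleavage of the right C–O bond (secured by tosylates on one ring and MOM ethers on the other) and no proton source for the betaine (aprotic medium, slow addition of 9).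

Step 11
Reactants: 19 4-[(2S,3S)-3-[3,5-bis(methoxymethoxy)phenyl]-6-chloro-4-(methoxymethoxy)-2,3-dihydro-1-benzofuran-2-yl]-1,3-phenylene bis(4-methylbenzenesulfonate); 20 4-acetoxy-3-methoxystyrene
Product: 21 4-[(2S,3S)-6-[(E)-2-(4-acetoxy-3-methoxyphenyl)ethenyl]-3-[3,5-bis(methoxymethoxy)phenyl]-4-(methoxymethoxy)-2,3-dihydro-1-benzofuran-2-yl]-1,3-phenylene bis(4-methylbenzenesulfonate)
Conditions: Pd2(dba)3 (2.5 mol%), P(t-Bu)3·HBF4 (10 mol%), Cy2NMe (1.5 equiv), 1,4-dioxane, 100 °C
Reagents that add atoms: none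
Why: Mizoroki–Heck reaction of an aryl chloride under Pd/P(t-Bu)3 catalysis, which inserts into C–Cl but leaves aryl sulfonates untouched; β-arylation of the styrene and syn-β-hydride elimination should give the (E)-stilbene without touching the C2 and C3 stereocentres.

Step 12
Reactants: 21 4-[(2S,3S)-6-[(E)-2-(4-acetoxy-3-methoxyphenyl)ethenyl]-3-[3,5-bis(methoxymethoxy)phenyl]-4-(methoxymethoxy)-2,3-dihydro-1-benzofuran-2-yl]-1,3-phenylene bis(4-methylbenzenesulfonate)
Product: 23 4-[(2S,3S)-6-[(E)-2-(4-acetoxy-3-methoxyphenyl)ethenyl]-3-(3,5-dihydroxyphenyl)-4-hydroxy-2,3-dihydro-1-benzofuran-2-yl]-1,3-phenylene bis(4-methylbenzenesulfonate), via tris(trimethylsilyl) ether 22 (not isolated)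
Conditions: TMSOTf (6 equiv), 2,2′-bipyridyl (9 equiv), MeCN, 0 °C to rt; then H2O, rt
Reagents that add atoms: trimethylsilyl triflate, C[Si](C)(C)OS(=O)(=O)C(F)(F)F (its silyl groups stand only in 22)
Why: Silyl triflate/2,2′-bipyridyl cleavage of aromatic MOM ethers: the acetal is silylated, the methoxymethyl cation is taken up by bipyridyl and the aryl TMS ethers are hydrolysed by water, a non-protic method that should spare the acetate, the tosylates, the stilbene and the benzylic C2–O1 bond (deactivated by the tosylated aryl ring).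

Step 13
Reactants: 23 4-[(2S,3S)-6-[(E)-2-(4-acetoxy-3-methoxyphenyl)ethenyl]-3-(3,5-dihydroxyphenyl)-4-hydroxy-2,3-dihydro-1-benzofuran-2-yl]-1,3-phenylene bis(4-methylbenzenesulfonate)
Product: 24 4-[(2S,3S)-3-(3,5-dihydroxyphenyl)-4-hydroxy-6-[(E)-2-(4-hydroxy-3-methoxyphenyl)ethenyl]-2,3-dihydro-1-benzofuran-2-yl]benzene-1,3-diol (CNP0136479.1)
Conditions: KOH (12 equiv), degassed MeOH–THF–H2O, 60 °C, Ar; then AcOH to pH 5, 0 °C
Reagents that add atoms: none
Why: Hydroxide attack at sulfur (aryl sulfonate cleavage) and at the acetate carbonyl (saponification) frees the last three phenols under oxygen-free conditions; no stereocentre is acidic enough to epimerise, and any reversible quinone-methide opening at C2 should reclose to the trans isomer dictated by C3.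

## Compound list

1 | 5-chlororesorcinol (5-chlorobenzene-1,3-diol) | Oc1cc(O)cc(Cl)c1 | starting material
2 | 3-chloro-5-(methoxymethoxy)phenol | COCOc1cc(O)cc(Cl)c1 | intermediate
3 | 3-chloro-5-(methoxymethoxy)phenyl N-isopropylcarbamate | COCOc1cc(Cl)cc(OC(=O)NC(C)C)c1 | intermediate
4 | 3-chloro-5-(methoxymethoxy)phenyl N-(tert-butyldimethylsilyl)-N-isopropylcarbamate (formed in the flask) | COCOc1cc(Cl)cc(OC(=O)N(C(C)C)[Si](C)(C)C(C)(C)C)c1 | intermediate
5 | 2-lithio derivative of 4, lithium between the carbamate and MOM oxygens (formed in the flask) | COCOc1cc(Cl)cc(OC(=O)N(C(C)C)[Si](C)(C)C(C)(C)C)c1[Li] | intermediate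
6 | 5-chloro-3-(methoxymethoxy)-2-(trimethylsilyl)phenyl N-(tert-butyldimethylsilyl)-N-isopropylcarbamate (formed in the flask) | COCOc1cc(Cl)cc(OC(=O)N(C(C)C)[Si](C)(C)C(C)(C)C)c1[Si](C)(C)C | intermediate
7 | 5-chloro-3-(methoxymethoxy)-2-(trimethylsilyl)phenyl N-isopropylcarbamate | COCOc1cc(Cl)cc(OC(=O)NC(C)C)c1[Si](C)(C)C | intermediate
8 | 5-chloro-3-(methoxymethoxy)-2-(trimethylsilyl)phenol (formed in the flask) | COCOc1cc(Cl)cc(O)c1[Si](C)(C)C | intermediate
9 | 5-chloro-3-(methoxymethoxy)-2-(trimethylsilyl)phenyl trifluoromethanesulfonate | COCOc1cc(Cl)cc(OS(=O)(=O)C(F)(F)F)c1[Si](C)(C)C | intermediate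
10 | 4-bromoresorcinol (4-bromobenzene-1,3-diol) | Oc1ccc(Br)c(O)c1 | starting material
11 | 4-bromo-1,3-phenylene bis(4-methylbenzenesulfonate) | Cc1ccc(cc1)S(=O)(=O)Oc1ccc(Br)c(OS(=O)(=O)c2ccc(C)cc2)c1 | intermediate
12 | 3,5-dihydroxybenzaldehyde | O=Cc1cc(O)cc(O)c1 | starting material
13 | 3,5-bis(methoxymethoxy)benzaldehyde | COCOc1cc(C=O)cc(OCOC)c1 | intermediate
14 | 1,3-bis(methoxymethoxy)-5-vinylbenzene | COCOc1cc(C=C)cc(OCOC)c1 | intermediate
15 | 4-[(E)-2-[3,5-bis(methoxymethoxy)phenyl]ethenyl]-1,3-phenylene bis(4-methylbenzenesulfonate) | COCOc1cc(/C=C/c2ccc(OS(=O)(=O)c3ccc(C)cc3)cc2OS(=O)(=O)c2ccc(C)cc2)cc(OCOC)c1 | intermediate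
16 | 4-[(2R,3R)-3-[3,5-bis(methoxymethoxy)phenyl]oxiran-2-yl]-1,3-phenylene bis(4-methylbenzenesulfonate) | O1[C@H](c2ccc(OS(=O)(=O)c3ccc(C)cc3)cc2OS(=O)(=O)c2ccc(C)cc2)[C@H]1c1cc(OCOC)cc(OCOC)c1 | intermediate
17 | 5-chloro-3-(methoxymethoxy)benzyne (formed in the flask) | COCOC1=CC(Cl)=CC#C1 | intermediate
18 | aryloxonium betaine: epoxide oxygen of 16 bound to the distal aryne carbon, carbanion on the carbon next to OMOM (formed in the flask) | COCOC1=CC(Cl)=CC([O+]2[C@H](c3ccc(OS(=O)(=O)c4ccc(C)cc4)cc3OS(=O)(=O)c3ccc(C)cc3)[C@H]2c2cc(OCOC)cc(OCOC)c2)=[C-]1 | intermediate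
19 | 4-[(2S,3S)-3-[3,5-bis(methoxymethoxy)phenyl]-6-chloro-4-(methoxymethoxy)-2,3-dihydro-1-benzofuran-2-yl]-1,3-phenylene bis(4-methylbenzenesulfonate) | Clc1cc(OCOC)c2c(c1)O[C@H](c1ccc(OS(=O)(=O)c3ccc(C)cc3)cc1OS(=O)(=O)c1ccc(C)cc1)[C@H]2c1cc(OCOC)cc(OCOC)c1 | intermediate
20 | 4-acetoxy-3-methoxystyrene (2-methoxy-4-vinylphenyl acetate) | COc1cc(C=C)ccc1OC(C)=O | starting material
21 | 4-[(2S,3S)-6-[(E)-2-(4-acetoxy-3-methoxyphenyl)ethenyl]-3-[3,5-bis(methoxymethoxy)phenyl]-4-(methoxymethoxy)-2,3-dihydro-1-benzofuran-2-yl]-1,3-phenylene bis(4-methylbenzenesulfonate) | COc1cc(/C=C/c2cc(OCOC)c3c(c2)O[C@H](c2ccc(OS(=O)(=O)c4ccc(C)cc4)cc2OS(=O)(=O)c2ccc(C)cc2)[C@H]3c2cc(OCOC)cc(OCOC)c2)ccc1OC(C)=O | intermediate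
22 | tris(trimethylsilyl) ether of 23 (formed in the flask) | COc1cc(/C=C/c2cc(O[Si](C)(C)C)c3c(c2)O[C@H](c2ccc(OS(=O)(=O)c4ccc(C)cc4)cc2OS(=O)(=O)c2ccc(C)cc2)[C@H]3c2cc(O[Si](C)(C)C)cc(O[Si](C)(C)C)c2)ccc1OC(C)=O | intermediate
23 | 4-[(2S,3S)-6-[(E)-2-(4-acetoxy-3-methoxyphenyl)ethenyl]-3-(3,5-dihydroxyphenyl)-4-hydroxy-2,3-dihydro-1-benzofuran-2-yl]-1,3-phenylene bis(4-methylbenzenesulfonate) | COc1cc(/C=C/c2cc(O)c3c(c2)O[C@H](c2ccc(OS(=O)(=O)c4ccc(C)cc4)cc2OS(=O)(=O)c2ccc(C)cc2)[C@H]3c2cc(O)cc(O)c2)ccc1OC(C)=O | intermediate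
24 | 4-[(2S,3S)-3-(3,5-dihydroxyphenyl)-4-hydroxy-6-[(E)-2-(4-hydroxy-3-methoxyphenyl)ethenyl]-2,3-dihydro-1-benzofuran-2-yl]benzene-1,3-diol (CNP0136479.1) | COc1cc(/C=C/c2cc(O)c3c(c2)O[C@H](c2ccc(O)cc2O)[C@H]3c2cc(O)cc(O)c2)ccc1O | target

## Summary

Total step count: 13.
Longest linear sequence: 8 steps (steps 1–4 or 6–9, then 10–13).

## Steps most likely to fail

**Step 10 (proposed new method).** The hindered, electron-poor epoxide oxygen may capture the aryne too slowly, so that the aryne is consumed by itself or by fluoride. The betaine may also ionise at the wrong C–O bond, undergo a hydride shift, or be quenched by internal proton transfer from an epoxide C–H; ring closure may lose part of its trans selectivity.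
Fallback: the same dihydrobenzofuran is assembled by a [4+1] annulation of an o-quinone methide with a sulfonium ylide, a known reaction type that forms O1–C2 and C2–C3 instead. It sets out from aryllithium 5 (generated from 3 as in step 3) and aldehyde 13 and comes back at 19.
- 5 is quenched with 13 instead of TMSCl; aqueous NaHSO4 work-up should give the racemic carbamate benzhydrol F1.
- Cleavage of the carbamate (DBU, Et2NH, MeCN) should give the o-hydroxybenzhydrol F2.
- The ylide partner comes from commercial 2,4-dihydroxybenzaldehyde: tosylation as in step 5 should give the aldehyde F3, and NaBH4 reduction the benzyl alcohol F4.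
- trans-2,5-Dimethylthiolane with HBF4·OEt2 should convert F4 into the chiral sulfonium salt F5.
- F2 and F5 with Cs2CO3 in MeCN at 40–60 °C should generate the o-quinone methide and the ylide in the same flask. The ylide carbon adds to the exocyclic carbon and the phenoxide displaces the sulfide anti, which should give trans-19.
- The sense of induction of this sulfide is not assured; the enantiomer that delivers (2S,3S) would be used, and the enantiomeric purity raised by preparative chiral chromatography if needed.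

**Step 13.** Cleaving two aryl tosylates needs hot hydroxide while the product is a fully unprotected, oxidation-prone polyphenolic stilbene. Air oxidation of the phenolates, retro-oxa-Michael opening at C2 with solvent capture, or incomplete cleavage of the second sulfonate may erode the material.
Fallback: the harsh cleavage is moved to a robust stage and the last step becomes a mild methanolysis. It sets out from 19 and comes back at the target 24.
- 19 is detosylated (KOH, MeOH–THF–H2O, 60 °C) to the diphenol F6 and re-esterified (Ac2O, pyridine) to the diacetate F7.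
- Heck coupling with 20 as in step 11 should give the triacetate stilbene F8.
- MOM removal as in step 12 should give the triol triacetate F9.
- K2CO3 in degassed MeOH at 0 °C should then remove the three acetates to give 24.

**Step 11.** Oxidative addition into the aryl chloride may be slow, insertion into a C–OTs bond may compete at the temperature required, and α-arylation of the electron-rich styrene may give the branched regioisomer.
Fallback: the C6–vinyl bond is made by Suzuki–Miyaura coupling, which fixes regiochemistry and alkene geometry in the boron partner. It sets out from 19 and 20 and comes back at 21.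
- Cross-metathesis of 20 with vinylboronic acid pinacol ester (second-generation Ru–benzylidene catalyst, CH2Cl2, 40 °C) should give the (E)-styrylboronate F10.
- F10 is coupled with 19 (Pd2(dba)3, P(t-Bu)3, KF, THF–H2O, 60 °C) to give 21.

## Further compounds

F1 | step 10 | 2-{[3,5-bis(methoxymethoxy)phenyl](hydroxy)methyl}-5-chloro-3-(methoxymethoxy)phenyl N-isopropylcarbamate (racemic) | COCOc1cc(Cl)cc(OC(=O)NC(C)C)c1C(O)c1cc(OCOC)cc(OCOC)c1
F2 | step 10 | 2-{[3,5-bis(methoxymethoxy)phenyl](hydroxy)methyl}-5-chloro-3-(methoxymethoxy)phenol (racemic) | COCOc1cc(Cl)cc(O)c1C(O)c1cc(OCOC)cc(OCOC)c1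
F3 | step 10 | 4-formyl-1,3-phenylene bis(4-methylbenzenesulfonate) | Cc1ccc(cc1)S(=O)(=O)Oc1ccc(C=O)c(OS(=O)(=O)c2ccc(C)cc2)c1
F4 | step 10 | 4-(hydroxymethyl)-1,3-phenylene bis(4-methylbenzenesulfonate) | Cc1ccc(cc1)S(=O)(=O)Oc1ccc(CO)c(OS(=O)(=O)c2ccc(C)cc2)c1
F5 | step 10 | trans-1-[2,4-bis(tosyloxy)benzyl]-2,5-dimethylthiolan-1-ium tetrafluoroborate (one enantiomer, drawn without its configuration) | CC1CCC(C)[S+]1Cc1ccc(OS(=O)(=O)c2ccc(C)cc2)cc1OS(=O)(=O)c1ccc(C)cc1.F[B-](F)(F)F
F6 | step 13 | 4-[(2S,3S)-3-[3,5-bis(methoxymethoxy)phenyl]-6-chloro-4-(methoxymethoxy)-2,3-dihydro-1-benzofuran-2-yl]benzene-1,3-diol | Clc1cc(OCOC)c2c(c1)O[C@H](c1ccc(O)cc1O)[C@H]2c1cc(OCOC)cc(OCOC)c1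
F7 | step 13 | 4-[(2S,3S)-3-[3,5-bis(methoxymethoxy)phenyl]-6-chloro-4-(methoxymethoxy)-2,3-dihydro-1-benzofuran-2-yl]-1,3-phenylene diacetate | Clc1cc(OCOC)c2c(c1)O[C@H](c1ccc(OC(C)=O)cc1OC(C)=O)[C@H]2c1cc(OCOC)cc(OCOC)c1
F8 | step 13 | 4-[(2S,3S)-6-[(E)-2-(4-acetoxy-3-methoxyphenyl)ethenyl]-3-[3,5-bis(methoxymethoxy)phenyl]-4-(methoxymethoxy)-2,3-dihydro-1-benzofuran-2-yl]-1,3-phenylene diacetate | COc1cc(/C=C/c2cc(OCOC)c3c(c2)O[C@H](c2ccc(OC(C)=O)cc2OC(C)=O)[C@H]3c2cc(OCOC)cc(OCOC)c2)ccc1OC(C)=O
F9 | step 13 | 4-[(2S,3S)-6-[(E)-2-(4-acetoxy-3-methoxyphenyl)ethenyl]-3-(3,5-dihydroxyphenyl)-4-hydroxy-2,3-dihydro-1-benzofuran-2-yl]-1,3-phenylene diacetate | COc1cc(/C=C/c2cc(O)c3c(c2)O[C@H](c2ccc(OC(C)=O)cc2OC(C)=O)[C@H]3c2cc(O)cc(O)c2)ccc1OC(C)=O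
F10 | step 11 | 2-methoxy-4-[(E)-2-(4,4,5,5-tetramethyl-1,3,2-dioxaborolan-2-yl)ethenyl]phenyl acetate | COc1cc(/C=C/B2OC(C)(C)C(C)(C)O2)ccc1OC(C)=O
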